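**Retrosynthetic overview**
1. 25 ⇐ 24 (TBS removal) ⇐ β,γ-epoxy ketone 23, whose E1cB opening gives C2=C3 and the C4–OH ⇐ OH-directed epoxidation of cyclohex-3-enone 22. C4 is thus relayed from C6.
2. The carbocycle comes from RCM (C3=C4) of the two allyl arms of 20. One arm is installed by vinyl-cuprate opening of epoxide 15 (C5–C4), the other by allyl Grignard addition to aldehyde 18 (C1–C2).
3. C6 is set by Sharpless epoxidation of 2-methylene alcohol 14. This alcohol is made from aldehyde 10 by Mannich methylenation (C5) and 1,2-reduction.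
4. The key bond is C1'–C2'. Catalytic asymmetric carbonyl allylation of (Z)-hexadec-9-enal 3 with allylstannane 4 sets C2' and brings in C1', C6 and C1.
5. Ring order: the oxirane of 15 (opened in step 10), then the cyclohexene ring (the only ring kept), then the fused oxirane of 23 (opened in the same flask).

Assumption: target atoms are labelled C1 (C=O) to C6 (carbinol carbon carrying the chain) in the ring and C1'–C17' in the chain; TBS = tert-butyldimethylsilyl; commercial palmitoleic acid is taken as the pure Z isomer.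

**Step 1**
Reactants: 1 palmitoleic acid, (9Z)-hexadec-9-enoic acid
Product: 2 (9Z)-hexadec-9-en-1-ol
Conditions: LiAlH4 (1.5 equiv), THF, 0 °C to rt; then H2O
Reagents that add atoms: none
Why: Hydride reduction of the carboxylic acid with LiAlH4 stops at the primary alcohol and leaves the isolated Z-alkene untouched.

**Step 2**
Reactants: 2 (9Z)-hexadec-9-en-1-ol
Product: 3 (9Z)-hexadec-9-enal
Conditions: TEMPO (10 mol%), PhI(OAc)2 (1.1 equiv), CH2Cl2, rt
Reagents that add atoms: none
Why: The TEMPO/PhI(OAc)2 oxoammonium oxidation takes a primary alcohol to the aldehyde without over-oxidation or strong acid or base, so the Z-alkene neither migrates nor isomerises.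

**Step 3 (key step)**
Reactants: 3 (9Z)-hexadec-9-enal; 4 allyltributylstannane
Product: 6 (4S,12Z)-nonadeca-1,12-dien-4-ol, via tributylstannyl ether 5 (not isolated)
Conditions: (R)-BINOL (10 mol%), Ti(OiPr)4 (10 mol%), 4 Å MS, CH2Cl2, reflux 1 h; then 3 and 4 (1.2 equiv), −78 to −20 °C, 72 h; aq NaHCO3
Reagents that add atoms: allyltributylstannane (4), C=CC[Sn](CCCC)(CCCC)CCCC
Why: In this Keck asymmetric carbonyl allylation the (R)-BINOL/Ti(OiPr)4 Lewis acid activates the unbranched aldehyde and exposes its Re face to the allylstannane, which forms the C1'–C2' bond and sets C2' as (S) in typically 93–97% ee while the remote Z-alkene is a spectator.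

**Step 4**
Reactants: 6 (4S,12Z)-nonadeca-1,12-dien-4-ol
Product: 7 tert-butyl(dimethyl){[(4S,12Z)-nonadeca-1,12-dien-4-yl]oxy}silane
Conditions: TBSCl (1.3 equiv), imidazole (2.5 equiv), DMF, rt
Reagents that add atoms: tert-butyldimethylsilyl chloride, CC(C)(C)[Si](C)(C)Cl
Why: Imidazole-promoted silylation of the unhindered secondary alcohol gives an ether that survives every step up to the final fluoride treatment and does not touch the stereocentre.

**Step 5**
Reactants: 7 tert-butyl(dimethyl){[(4S,12Z)-nonadeca-1,12-dien-4-yl]oxy}silane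
Product: 9 (4S,12Z)-4-[(tert-butyldimethylsilyl)oxy]nonadec-12-en-1-ol, via B-alkyl-9-BBN adduct 8 (not isolated)
Conditions: 9-BBN (1.15 equiv), THF, 0 °C to rt; then 3 M NaOH, 30% H2O2, 0 °C
Reagents that add atoms: hydrogen peroxide, OO (oxygen of the new OH); 9-borabicyclo[3.3.1]nonane, [H]B1C2CCCC1CCC2 (its boron and carbons are found only in 8)
Why: In this Brown hydroboration–oxidation 9-BBN adds anti-Markovnikov to the monosubstituted alkene about a hundred times faster than to the internal Z-alkene, and alkaline peroxide then replaces boron by OH.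

**Step 6**
Reactants: 9 (4S,12Z)-4-[(tert-butyldimethylsilyl)oxy]nonadec-12-en-1-ol
Product: 10 (4S,12Z)-4-[(tert-butyldimethylsilyl)oxy]nonadec-12-enal
Conditions: TEMPO (10 mol%), PhI(OAc)2 (1.1 equiv), CH2Cl2, rt
Reagents that add atoms: none
Why: The same mild oxoammonium oxidation as in step 2 stops at the aldehyde and tolerates the silyl ether and the alkene.

**Step 7**
Reactants: 10 (4S,12Z)-4-[(tert-butyldimethylsilyl)oxy]nonadec-12-enal; 11 Eschenmoser's salt, [CH2=NMe2]I
Product: 13 (4S,12Z)-4-[(tert-butyldimethylsilyl)oxy]-2-methylidenenonadec-12-enal, via Mannich base 12 (not isolated)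
Conditions: 11 (3 equiv), Et3N (6 equiv), CH2Cl2, rt, 16 h
Reagents that add atoms: Eschenmoser's salt (11), C[N+](C)=C.[I-]
Why: A Mannich reaction of the aldehyde enol at its only α-carbon, followed by E1cB loss of dimethylamine (which also erases the transient α-stereocentre), gives the α-methylene aldehyde, and the silyloxy group is γ to the carbonyl and cannot be eliminated.

**Step 8**
Reactants: 13 (4S,12Z)-4-[(tert-butyldimethylsilyl)oxy]-2-methylidenenonadec-12-enal
Product: 14 (4S,12Z)-4-[(tert-butyldimethylsilyl)oxy]-2-methylidenenonadec-12-en-1-ol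
Conditions: NaBH4 (1 equiv), CeCl3·7H2O (1 equiv), MeOH, 0 °C
Reagents that add atoms: none
Why: The Luche reduction gives clean 1,2-reduction of the enal to the 2-substituted allylic alcohol without conjugate reduction.

**Step 9**
Reactants: 14 (4S,12Z)-4-[(tert-butyldimethylsilyl)oxy]-2-methylidenenonadec-12-en-1-ol
Product: 15 [(2S)-2-{(2S,10Z)-2-[(tert-butyldimethylsilyl)oxy]heptadec-10-en-1-yl}oxiran-2-yl]methanol
Conditions: Ti(OiPr)4 (20 mol%), L-(+)-diethyl tartrate (24 mol%), t-BuOOH (2 equiv, decane), 4 Å MS, CH2Cl2, −25 °C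
Reagents that add atoms: tert-butyl hydroperoxide, CC(C)(C)OO
Why: The Sharpless asymmetric epoxidation touches only the alkene of the allylic alcohol, and with L-(+)-DET oxygen is delivered to the face that makes the fully substituted oxirane carbon (S), as for other 2-alkylallyl alcohols, which is the spatial arrangement of C6 in the target (named R there only because ligand ranks change), the distant C2' centre having little influence.

**Step 10**
Reactants: 15 [(2S)-2-{(2S,10Z)-2-[(tert-butyldimethylsilyl)oxy]heptadec-10-en-1-yl}oxiran-2-yl]methanol; 16 vinylmagnesium bromide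
Product: 17 (2S,4S,12Z)-4-[(tert-butyldimethylsilyl)oxy]-2-(prop-2-en-1-yl)nonadec-12-ene-1,2-diol
Conditions: 16 (4 equiv), CuI (20 mol%), THF, −40 to 0 °C; aq NH4Cl
Reagents that add atoms: vinylmagnesium bromide (16), C=C[Mg]Br
Why: The copper-catalysed SN2 opening occurs at the unsubstituted oxirane CH2 (C5), so the C6–O bond and its configuration are retained, and a Payne shift would lead to the same stereoisomer.

**Step 11**
Reactants: 17 (2S,4S,12Z)-4-[(tert-butyldimethylsilyl)oxy]-2-(prop-2-en-1-yl)nonadec-12-ene-1,2-diol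
Product: 18 (2S,4S,12Z)-4-[(tert-butyldimethylsilyl)oxy]-2-hydroxy-2-(prop-2-en-1-yl)nonadec-12-enal
Conditions: Dess–Martin periodinane (1.2 equiv), pyridine (3 equiv), CH2Cl2, 0 °C
Reagents that add atoms: none
Why: The Dess–Martin oxidation converts the only oxidisable (primary) hydroxyl into the aldehyde without glycol cleavage, and the quaternary α-carbon cannot epimerise.

**Step 12**
Reactants: 18 (2S,4S,12Z)-4-[(tert-butyldimethylsilyl)oxy]-2-hydroxy-2-(prop-2-en-1-yl)nonadec-12-enal; 19 allylmagnesium bromide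
Product: 20 (5S,7S,15Z)-7-[(tert-butyldimethylsilyl)oxy]-5-(prop-2-en-1-yl)docosa-1,15-diene-4,5-diol (C4 epimers)
Conditions: 19 (2.5 equiv), Et2O, −78 °C; aq NH4Cl
Reagents that add atoms: allylmagnesium bromide (19), C=CC[Mg]Br
Why: Grignard carbonyl allylation of the aldehyde is fast and clean, and the new carbinol centre (C1) is formed without useful control and carried on as both epimers because step 14 turns it into the carbonyl carbon.

**Step 13**
Reactants: 20 (5S,7S,15Z)-7-[(tert-butyldimethylsilyl)oxy]-5-(prop-2-en-1-yl)docosa-1,15-diene-4,5-diol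
Product: 21 (1S)-1-{(2S,10Z)-2-[(tert-butyldimethylsilyl)oxy]heptadec-10-en-1-yl}cyclohex-4-ene-1,2-diol (C2 epimers)
Conditions: RuCl2(=CHPh)(PCy3)2 (first-generation Grubbs catalyst, 5 mol%), CH2Cl2 (5 mM), 40 °C
Reagents that add atoms: none
Why: In this ring-closing metathesis the two unhindered monosubstituted allyl arms close the six-membered ring far faster than the first-generation catalyst engages the internal 1,2-disubstituted Z-alkene.

**Step 14**
Reactants: 21 (1S)-1-{(2S,10Z)-2-[(tert-butyldimethylsilyl)oxy]heptadec-10-en-1-yl}cyclohex-4-ene-1,2-diol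
Product: 22 (6S)-6-{(2S,10Z)-2-[(tert-butyldimethylsilyl)oxy]heptadec-10-en-1-yl}-6-hydroxycyclohex-3-en-1-one
Conditions: Dess–Martin periodinane (1.3 equiv), pyridine (3 equiv), CH2Cl2, 0 °C; used at once
Reagents that add atoms: none
Why: The buffered Dess–Martin oxidation of the only secondary hydroxyl merges both epimers into one ketol under neutral conditions that neither cleave the diol nor move the β,γ-double bond into conjugation.

**Step 15**
Reactants: 22 (6S)-6-{(2S,10Z)-2-[(tert-butyldimethylsilyl)oxy]heptadec-10-en-1-yl}-6-hydroxycyclohex-3-en-1-one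
Product: 24 (4S,6S)-6-{(2S,10Z)-2-[(tert-butyldimethylsilyl)oxy]heptadec-10-en-1-yl}-4,6-dihydroxycyclohex-2-en-1-one, via epoxy ketone 23 (not isolated)
Conditions: VO(acac)2 (5 mol%), t-BuOOH (1.1 equiv, decane), CH2Cl2, 0 °C to rt; then Et3N (0.5 equiv), rt
Reagents that add atoms: tert-butyl hydroperoxide, CC(C)(C)OO
Why: In this hydroxyl-directed VO(acac)2/t-BuOOH epoxidation the axial tertiary homoallylic OH binds vanadium and delivers oxygen to its own face of the ring alkene faster than the undirected chain alkene reacts, so the C4–O bond forms cis to the C6–OH, and Et3N then opens the β,γ-epoxy ketone by E1cB elimination to the γ-hydroxy enone without touching that C–O bond, giving (4S).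

**Step 16**
Reactants: 24 (4S,6S)-6-{(2S,10Z)-2-[(tert-butyldimethylsilyl)oxy]heptadec-10-en-1-yl}-4,6-dihydroxycyclohex-2-en-1-one
Product: 25 (4S,6R)-4,6-dihydroxy-6-[(2S,10Z)-2-hydroxyheptadec-10-en-1-yl]cyclohex-2-en-1-one
Conditions: HF·pyridine, THF, 0 °C to rt
Reagents that add atoms: none
Why: Fluoride-driven desilylation under weakly acidic conditions frees the C2' hydroxyl without base-induced damage to the γ-hydroxy enone or the ketol, and no stereocentre is touched (C6 changes descriptor from S to R by ranking only).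

**Compound list**
1 | palmitoleic acid, (9Z)-hexadec-9-enoic acid | CCCCCC/C=C\CCCCCCCC(=O)O | starting material
2 | (9Z)-hexadec-9-en-1-ol | CCCCCC/C=C\CCCCCCCCO | intermediate
3 | (9Z)-hexadec-9-enal | CCCCCC/C=C\CCCCCCCC=O | intermediate
4 | allyltributylstannane | C=CC[Sn](CCCC)(CCCC)CCCC | starting material
5 | tributyl{[(4S,12Z)-nonadeca-1,12-dien-4-yl]oxy}stannane | CCCCCC/C=C\CCCCCCC[C@H](O[Sn](CCCC)(CCCC)CCCC)CC=C | intermediate (not isolated)
6 | (4S,12Z)-nonadeca-1,12-dien-4-ol | CCCCCC/C=C\CCCCCCC[C@H](O)CC=C | intermediate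
7 | tert-butyl(dimethyl){[(4S,12Z)-nonadeca-1,12-dien-4-yl]oxy}silane | CCCCCC/C=C\CCCCCCC[C@H](O[Si](C)(C)C(C)(C)C)CC=C | intermediate
8 | 9-{(4R,12Z)-4-[(tert-butyldimethylsilyl)oxy]nonadec-12-en-1-yl}-9-borabicyclo[3.3.1]nonane (same spatial arrangement as 7; the descriptor changes because boron ranks below carbon) | CCCCCC/C=C\CCCCCCC[C@H](O[Si](C)(C)C(C)(C)C)CCCB1C2CCCC1CCC2 | intermediate (not isolated)
9 | (4S,12Z)-4-[(tert-butyldimethylsilyl)oxy]nonadec-12-en-1-ol | CCCCCC/C=C\CCCCCCC[C@H](O[Si](C)(C)C(C)(C)C)CCCO | intermediate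
10 | (4S,12Z)-4-[(tert-butyldimethylsilyl)oxy]nonadec-12-enal | CCCCCC/C=C\CCCCCCC[C@H](O[Si](C)(C)C(C)(C)C)CCC=O | intermediate
11 | Eschenmoser's salt, N,N-dimethylmethaniminium iodide | C[N+](C)=C.[I-] | starting material
12 | (4S,12Z)-4-[(tert-butyldimethylsilyl)oxy]-2-[(dimethylamino)methyl]nonadec-12-enal (C2 epimers) | CCCCCC/C=C\CCCCCCC[C@H](O[Si](C)(C)C(C)(C)C)CC(CN(C)C)C=O | intermediate (not isolated)
13 | (4S,12Z)-4-[(tert-butyldimethylsilyl)oxy]-2-methylidenenonadec-12-enal | CCCCCC/C=C\CCCCCCC[C@H](O[Si](C)(C)C(C)(C)C)CC(=C)C=O | intermediate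
14 | (4S,12Z)-4-[(tert-butyldimethylsilyl)oxy]-2-methylidenenonadec-12-en-1-ol | CCCCCC/C=C\CCCCCCC[C@H](O[Si](C)(C)C(C)(C)C)CC(=C)CO | intermediate
15 | [(2S)-2-{(2S,10Z)-2-[(tert-butyldimethylsilyl)oxy]heptadec-10-en-1-yl}oxiran-2-yl]methanol | CCCCCC/C=C\CCCCCCC[C@H](O[Si](C)(C)C(C)(C)C)C[C@]1(CO)CO1 | intermediate
16 | vinylmagnesium bromide | C=C[Mg]Br | starting material
17 | (2S,4S,12Z)-4-[(tert-butyldimethylsilyl)oxy]-2-(prop-2-en-1-yl)nonadec-12-ene-1,2-diol | CCCCCC/C=C\CCCCCCC[C@H](O[Si](C)(C)C(C)(C)C)C[C@](O)(CO)CC=C | intermediate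
18 | (2S,4S,12Z)-4-[(tert-butyldimethylsilyl)oxy]-2-hydroxy-2-(prop-2-en-1-yl)nonadec-12-enal | CCCCCC/C=C\CCCCCCC[C@H](O[Si](C)(C)C(C)(C)C)C[C@](O)(C=O)CC=C | intermediate
19 | allylmagnesium bromide | C=CC[Mg]Br | starting material
20 | (5S,7S,15Z)-7-[(tert-butyldimethylsilyl)oxy]-5-(prop-2-en-1-yl)docosa-1,15-diene-4,5-diol (C4 epimers) | CCCCCC/C=C\CCCCCCC[C@H](O[Si](C)(C)C(C)(C)C)C[C@](O)(C(O)CC=C)CC=C | intermediate
21 | (1S)-1-{(2S,10Z)-2-[(tert-butyldimethylsilyl)oxy]heptadec-10-en-1-yl}cyclohex-4-ene-1,2-diol (C2 epimers) | CCCCCC/C=C\CCCCCCC[C@H](O[Si](C)(C)C(C)(C)C)C[C@@]1(O)CC=CCC1O | intermediate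
22 | (6S)-6-{(2S,10Z)-2-[(tert-butyldimethylsilyl)oxy]heptadec-10-en-1-yl}-6-hydroxycyclohex-3-en-1-one | CCCCCC/C=C\CCCCCCC[C@H](O[Si](C)(C)C(C)(C)C)C[C@@]1(O)CC=CCC1=O | intermediate
23 | (1R,4S,6S)-4-{(2S,10Z)-2-[(tert-butyldimethylsilyl)oxy]heptadec-10-en-1-yl}-4-hydroxy-7-oxabicyclo[4.1.0]heptan-3-one | CCCCCC/C=C\CCCCCCC[C@H](O[Si](C)(C)C(C)(C)C)C[C@@]1(O)C[C@@H]2O[C@@H]2CC1=O | intermediate (not isolated)
24 | (4S,6S)-6-{(2S,10Z)-2-[(tert-butyldimethylsilyl)oxy]heptadec-10-en-1-yl}-4,6-dihydroxycyclohex-2-en-1-one | CCCCCC/C=C\CCCCCCC[C@H](O[Si](C)(C)C(C)(C)C)C[C@@]1(O)C[C@H](O)C=CC1=O | intermediate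
25 | (4S,6R)-4,6-dihydroxy-6-[(2S,10Z)-2-hydroxyheptadec-10-en-1-yl]cyclohex-2-en-1-one | CCCCCC/C=C\CCCCCCC[C@H](O)C[C@@]1(O)C[C@H](O)C=CC1=O | target

**Total steps:** 16. **Longest linear sequence:** 16 steps (1 to 25).

**Three steps most likely to fail**

**Step 15.** Homoallylic direction gives only a moderate rate advantage over the isolated chain alkene, and its substrate 22 is the most fragile compound of the route because it can slip into conjugation.

The fallback is a tethered oxygen delivery that sets out from 21, so that 22 is never made, and comes back at 23.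
- Ac2O/pyridine acetylates only the secondary hydroxyl to give the monoacetate F1.
- Boc2O/DMAP turns the tertiary hydroxyl into the tert-butyl carbonate F2.
- I2 in MeCN at −20 °C in the dark closes the carbonate oxygen onto C4 and gives the bridged iodo carbonate F3. Only the ring alkene has an internal nucleophile, and the new C4–O bond is necessarily cis to the C6 oxygen.
- K2CO3/MeOH removes carbonate and acetate, and the freed C4 alkoxide displaces the trans iodide to give the syn-epoxy diol F4.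
- Dess–Martin oxidation of its only secondary hydroxyl gives 23, which is treated with Et3N as in step 15.

**Step 9.** 1,1-Disubstituted allylic alcohols give somewhat lower selectivity than other olefin classes, and their 2,2-disubstituted epoxides are easily opened by the titanium alkoxides.

The fallback replaces reagent control by substrate control from C2'. It sets out from 6 and comes back at 17.
- Hydroboration–oxidation (9-BBN, 2.2 equiv; H2O2/NaOH) gives the 1,4-diol F5.
- TEMPO/PhI(OAc)2 closes it to the γ-lactone F6.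
- LiN(iPr)2 and allyl bromide give the α-allyl lactone F7 (epimers, irrelevant).
- KN(SiMe3)2 followed by 2-(phenylsulfonyl)-3-phenyloxaziridine hydroxylates the enolate on the face away from the C5 chain to give the trans hydroxy lactone F8.
- LiAlH4 gives the triol F9.
- TBSCl (2.2 equiv)/imidazole gives the bis-silyl ether F10, with the tertiary OH untouched.
- HF·pyridine buffered by pyridine at 0 °C removes only the primary silyl group to give 17.

**Step 5.** The yield depends on 9-BBN distinguishing the terminal alkene from the chain Z-alkene.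

The fallback brings in the 2-methylene-3-oxypropyl unit in the allylation itself. It needs no hydroboration or methylenation, sets out from 3 and comes back at 14.
- Bu3SnLi and 3-chloro-2-(chloromethyl)prop-1-ene give 2-(chloromethyl)-3-(tributylstannyl)prop-1-ene F11.
- The same (R)-BINOL/Ti(OiPr)4 catalyst adds it to the Re face of 3 to give the chloro alcohol F12.
- TBSCl/imidazole gives the silyl ether F13.
- KOAc in DMF displaces the allylic chloride to give the allylic acetate F14.
- K2CO3/MeOH gives 14.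

**Further compounds**
F1 | step 15 | (2S)-2-{(2S,10Z)-2-[(tert-butyldimethylsilyl)oxy]heptadec-10-en-1-yl}-2-hydroxycyclohex-4-en-1-yl acetate (C1 epimers) | CCCCCC/C=C\CCCCCCC[C@H](O[Si](C)(C)C(C)(C)C)C[C@@]1(O)CC=CCC1OC(C)=O
F2 | step 15 | tert-butyl carbonate of the tertiary hydroxyl of F1 | CCCCCC/C=C\CCCCCCC[C@H](O[Si](C)(C)C(C)(C)C)C[C@@]1(OC(=O)OC(C)(C)C)CC=CCC1OC(C)=O
F3 | step 15 | bridged iodo carbonate (2,4-dioxabicyclo[3.3.1]nonan-3-one; C6–O–CO–O–C4, iodine on C3 trans to the C4 oxygen, acetate on C1) | CCCCCC/C=C\CCCCCCC[C@H](O[Si](C)(C)C(C)(C)C)C[C@]12C[C@H](OC(=O)O1)[C@@H](I)CC2OC(C)=O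
F4 | step 15 | (1R,4S,6S)-4-{(2S,10Z)-2-[(tert-butyldimethylsilyl)oxy]heptadec-10-en-1-yl}-7-oxabicyclo[4.1.0]heptane-3,4-diol (C3 epimers) | CCCCCC/C=C\CCCCCCC[C@H](O[Si](C)(C)C(C)(C)C)C[C@@]1(O)C[C@@H]2O[C@@H]2CC1O
F5 | step 9 | (4S,12Z)-nonadec-12-ene-1,4-diol | CCCCCC/C=C\CCCCCCC[C@H](O)CCCO
F6 | step 9 | (5S)-5-[(8Z)-pentadec-8-en-1-yl]oxolan-2-one | CCCCCC/C=C\CCCCCCC[C@H]1CCC(=O)O1
F7 | step 9 | (5S)-5-[(8Z)-pentadec-8-en-1-yl]-3-(prop-2-en-1-yl)oxolan-2-one (C3 epimers) | CCCCCC/C=C\CCCCCCC[C@H]1CC(CC=C)C(=O)O1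
F8 | step 9 | (3S,5S)-3-hydroxy-5-[(8Z)-pentadec-8-en-1-yl]-3-(prop-2-en-1-yl)oxolan-2-one | CCCCCC/C=C\CCCCCCC[C@H]1C[C@@](O)(CC=C)C(=O)O1
F9 | step 9 | (2S,4S,12Z)-2-(prop-2-en-1-yl)nonadec-12-ene-1,2,4-triol | CCCCCC/C=C\CCCCCCC[C@H](O)C[C@](O)(CO)CC=C
F10 | step 9 | 1,4-bis-O-(tert-butyldimethylsilyl) ether of F9 | CCCCCC/C=C\CCCCCCC[C@H](O[Si](C)(C)C(C)(C)C)C[C@](O)(CO[Si](C)(C)C(C)(C)C)CC=C
F11 | step 5 | 2-(chloromethyl)-3-(tributylstannyl)prop-1-ene | C=C(CCl)C[Sn](CCCC)(CCCC)CCCC
F12 | step 5 | (4S,12Z)-2-(chloromethyl)nonadeca-1,12-dien-4-ol | CCCCCC/C=C\CCCCCCC[C@H](O)CC(=C)CCl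
F13 | step 5 | tert-butyl{[(4S,12Z)-2-(chloromethyl)nonadeca-1,12-dien-4-yl]oxy}dimethylsilane | CCCCCC/C=C\CCCCCCC[C@H](O[Si](C)(C)C(C)(C)C)CC(=C)CCl
F14 | step 5 | (4S,12Z)-4-[(tert-butyldimethylsilyl)oxy]-2-methylidenenonadec-12-en-1-yl acetate | CCCCCC/C=C\CCCCCCC[C@H](O[Si](C)(C)C(C)(C)C)CC(=C)COC(C)=O
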